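**Plan**
1. Retrosynthetic cuts, in order: the C8 ester C–O bond (side-chain acid), C11=C13, the O–C10 ether bond (back to a C5 alcohol and a C9=C10 alkene), then C1–C2 of the ten-membered ring by a retro-Cope step that re-forms C4–C9.
2. Feature used: C1–C2 is three atoms from C4 (through C3) and from C9 (through C10), so the carbocycle C1–C10 with its C3=C4 enoate is the [3,3] isomer of a cyclohexane C4–C9 carrying vinyl and CO2Me on C4 and a cis isopropenyl on C9.
3. That cyclohexane is cut at C9–C10 and C4–C15 (cuprate addition and carboxylation of a 1,3-diene ester), at C5–O/C6–O (osmylation) and at C8–O (iodolactonisation), back to a Birch-reduced benzoate whose ester carbon becomes C3.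
4. Forward ring order: carbocycle from the arene, a temporary cis C8 lactone, the trans C6 γ-lactone, the ten-membered ring by Cope ring expansion, then the oxygen bridge (two seven-membered rings) by transannular etherification; the acyl side chain comes last.
5. Stereochemistry: C7/C8 from a catalyst-controlled desymmetrising iodolactonisation; C9 anti to O8; C4 anti to C9; C5/C6 by hydroxyl-directed osmylation; alkene geometries from the lactone-locked chair; C10 from the bridge; the side-chain centre from resolution.

Key step: step 13

**Remarks**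
- Locants of the target are used throughout: C10 methyl-bearing ether carbon; C1, C2 CH2; C3 vinylic CH; C4 ester-bearing carbon; C5 ether CH; C6 lactone O–CH; C7; C8 acyloxy CH; C9 CH2; C11, C12, C13 lactone α-carbon, carbonyl, methylene; C14 methyl; C15 ester carbon. With C4→C9 drawn clockwise, β is the face carrying O5 and O6 and α the opposite face.
- Assumption: 2-[4-(methoxycarbonyl)phenyl]acetic acid, the benzoate mono-methyl ester of 4-(carboxymethyl)benzoic acid, is bought as such.
- Assumption: the catalyst of step 2 favours the enantiomer drawn; if it favours the mirror image, its pseudo-enantiomer hydroquinine 1,4-phthalazinediyl diether is used.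
- Assumption: the S enantiomer collected in step 18 is identified by its sign of rotation.

**Route**

Step 1
Reactants: 1 2-[4-(methoxycarbonyl)phenyl]acetic acid
Product: 3 2-[4-(methoxycarbonyl)cyclohexa-2,5-dien-1-yl]acetic acid (cis/trans mixture at C4/C7), via dilithium dienolate 2 (not isolated)
Conditions: Li (3.3 equiv), NH3(l)/THF, t-BuOH (1.5 equiv), −78 °C; then NH4Cl; H3O+ to pH 3
Reagents that add atoms: none
Why: Birch reduction of the benzoate ring stops at the 1,4-dihydro stage because tert-butanol protonates C7 and the resulting ester dienolate 2 is not reduced further, kinetic α-protonation on quench keeps the two alkenes skipped, and the C4/C7 relationship is left open because C4 is flattened again in step 3.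

Step 2
Reactants: 3 2-[4-(methoxycarbonyl)cyclohexa-2,5-dien-1-yl]acetic acid
Product: 4 cis-fused iodolactone (O8 α, C11 α, iodine on C9 β, both C4 epimers)
Conditions: N-iodosuccinimide (1.2 equiv), hydroquinidine 1,4-phthalazinediyl diether [(DHQD)2PHAL] (10 mol %), CHCl3/toluene, −40 °C
Reagents that add atoms: N-iodosuccinimide, O=C1CCC(=O)N1I
Why: Catalytic enantioselective 5-exo iodolactonisation should fix C7, C8 and C9 at once, because the C12 carboxylate can reach C8 only from the face of its own tether (cis fusion), iodine adds anti at C9, and the chiral ammonium carboxylate ion pair selects one of the two enantiotopic ring alkenes as in desymmetrising halolactonisations of other cyclohexadienyl acids.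

Step 3
Reactants: 4 cis-fused iodolactone
Product: 6 methyl 3-hydroxy-4-[2-oxo-2-(pyrrolidin-1-yl)ethyl]cyclohexa-1,5-diene-1-carboxylate (8α-OH and C11 cis), via diene lactone 5 (not isolated)
Conditions: DBU (1.1 equiv), CH2Cl2, 0 °C; then pyrrolidine (5 equiv), rt
Reagents that add atoms: pyrrolidine, C1CCNC1
Why: E1cB elimination removes the C4 hydrogen (acidified by the ester and the C5=C6 alkene) and iodide from C9 whichever C4 epimer is present, and aminolysis of the allylic γ-lactone then frees O8 and stores C12 as an amide that cannot re-lactonise under neutral or basic conditions, no stereocentre being touched.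

Step 4
Reactants: 6 hydroxy amide diene ester
Product: 7 8α-tert-butyldimethylsilyl ether of 6
Conditions: tert-butyldimethylsilyl chloride (1.5 equiv), imidazole (3 equiv), DMF, 0 °C → rt
Reagents that add atoms: tert-butyldimethylsilyl chloride, CC(C)(C)[Si](C)(C)Cl
Why: Standard silylation of the secondary allylic alcohol turns O8 into a non-leaving γ-substituent, so that the next step is a conjugate addition and not an allylic substitution or reductive loss of O8.

Step 5
Reactants: 7 silyl ether diene ester; 8 isopropenylmagnesium bromide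
Product: 10 malonic half-ester acid (9β-isopropenyl; on C4 the new CO2H α and CO2Me β), via bromomagnesium dienolate 9 (not isolated)
Conditions: 8 (2.4 equiv), CuBr·SMe2 (1.2 equiv), THF, −40 °C; 7, −78 → −30 °C; then CO2 (g), −30 → 0 °C; 1 M HCl
Reagents that add atoms: carbon dioxide, O=C=O
Why: Organocuprate 1,4-addition followed by enolate carboxylation should deliver isopropenyl to C9 anti to the γ-silyloxy group on C8 and then carboxylate the cross-conjugated dienolate 9 at its α-carbon C4 on the face opposite to the new vicinal isopropenyl group, as in three-component enone couplings, so that C9 and the quaternary C4 are set in one operation and the CO2-derived carboxyl becomes C15.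

Step 6
Reactants: 10 malonic half-ester acid
Product: 11 hydroxy acid (C4: CH2OH β, CO2H α)
Conditions: LiBH4 (3 equiv), THF/MeOH (20:1), 0 °C → rt; 1 M HCl
Reagents that add atoms: none
Why: Chemoselective borohydride reduction takes the methyl ester (the former benzoate carbon, now C3) to the primary alcohol while the lithium carboxylate and the tertiary amide are not reduced, so the two C4 substituents are told apart without change at C4.

Step 7
Reactants: 11 hydroxy acid
Product: 12 hydroxy methyl ester (C4: CH2OH β, CO2Me α)
Conditions: Me3SiCHN2 (1.3 equiv), toluene/MeOH (4:1), 0 °C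
Reagents that add atoms: trimethylsilyldiazomethane, C[Si](C)(C)C=[N+]=[N-]
Why: Diazoalkane esterification of the hindered quaternary acid is neutral and leaves the primary alcohol, the silyl ether, the amide and the alkenes untouched.

Step 8
Reactants: 12 hydroxy methyl ester
Product: 14 5β,6β-diol (triol amide), via osmate ester 13 (not isolated)
Conditions: OsO4 (1.05 equiv), TMEDA (1.1 equiv), CH2Cl2, −78 °C; then aq Na2SO3, THF, 40 °C
Reagents that add atoms: osmium tetroxide, O=[Os](=O)(=O)=O
Why: In this Donohoe directed dihydroxylation the OsO4·TMEDA complex accepts a hydrogen bond from the homoallylic C4 hydroxymethyl group and is delivered syn to it onto the β face of the C5=C6 ring alkene in preference to the remote isopropenyl group, which sets C5 and C6 cis to each other and cis to C3.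

Step 9
Reactants: 14 triol amide
Product: 15 trans-fused 6,12-lactone diol (free 5β-OH and C4 CH2OH)
Conditions: AcOH/toluene (1:4), 80 °C
Reagents that add atoms: none
Why: Acid-mediated N→O acyl transfer (lactonisation of a γ-hydroxy amide) can only engage O6 because O8 is silylated, and since O6 is β and C11 α the γ-lactone is trans-fused, which locks the cyclohexane in the chair needed in step 13 while the weak acid spares the silyl ether and the isopropenyl group.

Step 10
Reactants: 15 trans-lactone diol
Product: 16 β-hydroxy aldehyde (C4: CHO β, CO2Me α)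
Conditions: 2,2,6,6-tetramethylpiperidin-1-oxyl (TEMPO, 0.1 equiv), PhI(OAc)2 (1.2 equiv), CH2Cl2, rt
Reagents that add atoms: none
Why: Oxoammonium oxidation is selective for the primary alcohol over the hindered secondary C5 alcohol and stops at the non-enolisable aldehyde under non-basic conditions that avoid retro-aldol cleavage of C4–C5.

Step 11
Reactants: 16 β-hydroxy aldehyde
Product: 17 5β-triethylsilyloxy aldehyde
Conditions: Et3SiOTf (1.5 equiv), 2,6-lutidine (3 equiv), CH2Cl2, −78 → −40 °C
Reagents that add atoms: triethylsilyl trifluoromethanesulfonate, CC[Si](CC)(CC)OS(=O)(=O)C(F)(F)F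
Why: Silylation with the triflate caps the axial C5 alcohol, so that no alkoxide can trigger retro-aldol cleavage in the Wittig step and no hydroxyl can add to the syn-axial isopropenyl group during the thermolysis.

Step 12
Reactants: 17 silyloxy aldehyde
Product: 18 lactone-fused cis-4-vinyl-9-isopropenylcyclohexane (5β-OTES, 8α-OTBS)
Conditions: Ph3PCH3Br (2.2 equiv), KN(SiMe3)2 (2.0 equiv), THF, 0 °C; then 17, −78 → 0 °C
Reagents that add atoms: methyltriphenylphosphonium bromide, C[P+](c1ccccc1)(c1ccccc1)c1ccccc1.[Br-]
Why: Wittig methylenation of the neopentyl aldehyde by the unstabilised ylide is much faster than attack on the lactone or the ester and installs the C3=C2 vinyl group cis to the C9 isopropenyl group without touching a stereocentre.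

Step 13
Reactants: 18 lactone-fused cis-divinylcyclohexane
Product: 19 ten-membered diene (13-norgermacra-3,9-dien-6,12-olide 15-oate; C9=C10 trans in the ring, C3=C4 with C2 cis to C5; 5β-OTES, 8α-OTBS)
Conditions: toluene (0.01 M), 2,6-di-tert-butyl-4-methylphenol (0.1 equiv), sealed tube, 160 °C
Reagents that add atoms: none
Why: This is a thermal Cope rearrangement, a concerted [3,3]-sigmatropic shift through the chair array C2–C3–C4–C9–C10–C1 in which C1–C2 forms as C4–C9 breaks, the closest precedent being the interconversion of cis-1,2-divinylcyclohexanes and (E,Z)-cyclodeca-1,5-dienes. The ten-membered carbocycle is closed by ring expansion, the new C1–C2 σ bond being made in a six-centre pericyclic mode while the six-membered ring opens. No stereocentre is created (C4 and C9 become sp2); two alkene geometries are set instead. The step needs one of the two possible chairs, and the trans-fused lactone secures it: with O6 and C11 held diequatorial the ring cannot flip, the C4 vinyl is equatorial and the C9 isopropenyl axial, so in the transition state C5 is pseudo-axial and the ester pseudo-equatorial, which places C2 cis to C5 in the C3=C4 enoate (required for the later seven-membered ether ring) and the trans geometry in C9=C10. The normally unfavourable equilibrium should be pushed forward by enoate conjugation, by loss of the quaternary C4 and by relief of the two syn-diaxial pairs of the locked chair (O5-silyl/isopropenyl and O8-silyl/CO2Me), and the diene is removed irreversibly in step 14.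

Step 14
Reactants: 19 ten-membered diene
Product: 21 5,10-oxygen-bridged lactone (8α-OTBS), via C5 alcohol 20 (not isolated)
Conditions: pyridinium p-toluenesulfonate (0.2 equiv), CH2Cl2/MeOH (5:1), 0 °C → rt; evaporate; then camphor-10-sulfonic acid (0.1 equiv), CH2Cl2, 0 °C
Reagents that add atoms: none
Why: Acid-catalysed methanolysis removes the triethylsilyl ether far faster than the tert-butyldimethylsilyl ether, and protonation of the strained trans C9=C10 alkene at C9 then gives the tertiary C10 cation (Markovnikov) that O5 captures across the ring (transannular hydroalkoxylation closing a seven-membered ring on either side of the bridge), the C10 configuration being the only one the one-atom bridge allows with O5 fixed on the β face.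

Step 15
Reactants: 21 bridged lactone
Product: 23 α-(dimethylaminomethyl) lactone (C11 epimers), via lithium lactone enolate 22 (not isolated)
Conditions: LiN(i-Pr)2 (1.1 equiv), THF, −78 °C; then Me2N=CH2+ I− (1.5 equiv), −78 → 0 °C
Reagents that add atoms: Eschenmoser's salt (N,N-dimethylmethyleneiminium iodide), C=[N+](C)C.[I-]
Why: Kinetic deprotonation should occur at the lactone α-CH2, which is more acidic and more accessible than the γ-hydrogens of the enoate, and the enolate 22 then undergoes a Mannich reaction with the iminium salt, the new C11 centre being of no consequence because it is flattened in step 16.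

Step 16
Reactants: 23 Mannich base
Product: 25 α-methylene lactone (8α-OTBS), via trimethylammonium iodide 24 (not isolated)
Conditions: MeI (10 equiv), CH2Cl2/MeOH, rt; then NaHCO3 (aq), EtOAc, rt
Reagents that add atoms: none
Why: Exhaustive N-methylation followed by base-induced E1cB (Hofmann-type) loss of trimethylamine is the standard end of the Eschenmoser methylenation and gives the C11=C13 exocyclic alkene under conditions too mild to affect the enoate or the silyl ether.

Step 17
Reactants: 25 α-methylene lactone silyl ether
Product: 26 8α-alcohol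
Conditions: HF·pyridine, pyridine, THF, 0 °C → rt
Reagents that add atoms: none
Why: Desilylation with buffered HF frees O8 without generating an alkoxide that could add to the methylene lactone or translactonise to a cis 8,12-lactone.

Step 18
Reactants: 27 racemic 2-hydroxy-2-methylbut-3-enoic acid
Product: 28 (S)-2-hydroxy-2-methylbut-3-enoic acid
Conditions: preparative supercritical-fluid chromatography, amylose tris(3,5-dimethylphenylcarbamate) stationary phase, CO2/MeOH (0.1% CF3CO2H)
Reagents that add atoms: none
Why: Chromatographic resolution on a chiral stationary phase separates the two enantiomers of the small α-hydroxy acid without any covalent change, so the quaternary centre of the side chain is obtained as a single enantiomer.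

Step 19
Reactants: 28 (S)-2-hydroxy-2-methylbut-3-enoic acid
Product: 30 (S)-2-methyl-2-(triethylsilyloxy)but-3-enoic acid, via bis(triethylsilyl) derivative 29 (not isolated)
Conditions: Et3SiOTf (2.4 equiv), 2,6-lutidine (3 equiv), CH2Cl2, 0 °C; then MeOH, rt
Reagents that add atoms: triethylsilyl trifluoromethanesulfonate, CC[Si](CC)(CC)OS(=O)(=O)C(F)(F)F
Why: Bis-silylation followed by selective methanolysis of the labile silyl ester leaves the tertiary silyl ether, masking the hydroxyl that would otherwise compete in the acylation, and does not touch the stereocentre.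

Step 20
Reactants: 26 8α-alcohol; 30 O-silyl side-chain acid
Product: 32 O-triethylsilyl ether of the target, via mixed trichlorobenzoic anhydride 31 (not isolated)
Conditions: 2,4,6-trichlorobenzoyl chloride (1.5 equiv), Et3N (2 equiv), 30, THF, rt; then 26, 4-(dimethylamino)pyridine (2 equiv), toluene, rt → 40 °C
Reagents that add atoms: none
Why: In this Yamaguchi esterification 4-(dimethylamino)pyridine attacks the mixed anhydride 31 at the less shielded acyl group and the acylpyridinium acylates the secondary C8 alcohol with retention at C8 and without affecting the non-epimerisable quaternary centre of the acid.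

Step 21
Reactants: 32 O-triethylsilyl ether of the target
Product: 33 CNP0325750.1
Conditions: HF·pyridine, pyridine, THF, 0 °C
Reagents that add atoms: none
Why: Fluoride-mediated cleavage of the tertiary triethylsilyl ether proceeds under buffered conditions that the two esters, the methylene lactone and the bridging ether tolerate, and releases the target.

**Compound list**
1 | 2-[4-(methoxycarbonyl)phenyl]acetic acid | COC(=O)c1ccc(CC(=O)O)cc1 | starting material
2 | dilithium dienolate of 3 (lithium ester enolate at C4, lithium carboxylate at C12) | [Li+].[Li+].COC([O-])=C1C=CC(CC(=O)[O-])C=C1 | intermediate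
3 | 2-[4-(methoxycarbonyl)cyclohexa-2,5-dien-1-yl]acetic acid, cis/trans mixture (C4 and C7 undefined, each isomer achiral) | COC(=O)C1C=CC(CC(=O)O)C=C1 | intermediate
4 | methyl 7-iodo-2-oxo-2,3,3a,6,7,7a-hexahydro-1-benzofuran-6-carboxylate; cis-fused C12–O8 γ-lactone, O8 α, C11 α, iodine on C9 β, both C4 epimers | O1[C@@H]2[C@@H](I)C(C(=O)OC)C=C[C@@H]2CC1=O | intermediate
5 | methyl 2-oxo-2,3,3a,7a-tetrahydro-1-benzofuran-6-carboxylate; cis-fused lactone, C4=C9 and C5=C6 | O1[C@@H]2C=C(C(=O)OC)C=C[C@@H]2CC1=O | intermediate
6 | methyl 3-hydroxy-4-[2-oxo-2-(pyrrolidin-1-yl)ethyl]cyclohexa-1,5-diene-1-carboxylate; 8α-OH cis to the C7 side chain | O[C@@H]1C=C(C(=O)OC)C=C[C@@H]1CC(=O)N2CCCC2 | intermediate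
7 | methyl 3-(tert-butyldimethylsilyloxy)-4-[2-oxo-2-(pyrrolidin-1-yl)ethyl]cyclohexa-1,5-diene-1-carboxylate; 8α-OTBS cis to the C7 side chain | CC(C)(C)[Si](C)(C)O[C@@H]1C=C(C(=O)OC)C=C[C@@H]1CC(=O)N2CCCC2 | intermediate
8 | isopropenylmagnesium bromide (prop-1-en-2-ylmagnesium bromide, commercial THF solution) | C=C(C)[Mg]Br | starting material
9 | bromomagnesium ester dienolate after 1,4-addition; 9β-isopropenyl, 8α-OTBS, C11 α | CC(C)(C)[Si](C)(C)O[C@@H]1[C@@H](C(C)=C)C(=C(OC)O[Mg]Br)C=C[C@@H]1CC(=O)N2CCCC2 | intermediate
10 | 1-(methoxycarbonyl)-5-(tert-butyldimethylsilyloxy)-4-[2-oxo-2-(pyrrolidin-1-yl)ethyl]-6-(prop-1-en-2-yl)cyclohex-2-ene-1-carboxylic acid; on C4 CO2H (C15) α and CO2Me β; 9β-isopropenyl, 8α-OTBS, C11 α | CC(C)(C)[Si](C)(C)O[C@@H]1[C@@H](C(C)=C)[C@](C(=O)OC)(C(=O)O)C=C[C@@H]1CC(=O)N2CCCC2 | intermediate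
11 | 1-(hydroxymethyl)-5-(tert-butyldimethylsilyloxy)-4-[2-oxo-2-(pyrrolidin-1-yl)ethyl]-6-(prop-1-en-2-yl)cyclohex-2-ene-1-carboxylic acid; on C4 CH2OH β and CO2H α | CC(C)(C)[Si](C)(C)O[C@@H]1[C@@H](C(C)=C)[C@](CO)(C(=O)O)C=C[C@@H]1CC(=O)N2CCCC2 | intermediate
12 | methyl ester of 11; on C4 CH2OH β and CO2Me α | CC(C)(C)[Si](C)(C)O[C@@H]1[C@@H](C(C)=C)[C@](CO)(C(=O)OC)C=C[C@@H]1CC(=O)N2CCCC2 | intermediate
13 | cyclic osmate ester (hexavalent osmium) of the 5β,6β-diol, TMEDA adduct | CC(C)(C)[Si](C)(C)O[C@@H]1[C@@H](C(C)=C)[C@](CO)(C(=O)OC)[C@H]2O[Os](=O)(=O)O[C@H]2[C@@H]1CC(=O)N3CCCC3.CN(C)CCN(C)C | intermediate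
14 | methyl 2,3-dihydroxy-1-(hydroxymethyl)-5-(tert-butyldimethylsilyloxy)-4-[2-oxo-2-(pyrrolidin-1-yl)ethyl]-6-(prop-1-en-2-yl)cyclohexane-1-carboxylate; 5β-OH, 6β-OH, C11 α, 8α-OTBS, 9β-isopropenyl, C4 CH2OH β | CC(C)(C)[Si](C)(C)O[C@@H]1[C@@H](C(C)=C)[C@](CO)(C(=O)OC)[C@@H](O)[C@@H](O)[C@@H]1CC(=O)N2CCCC2 | intermediate
15 | methyl 7-hydroxy-6-(hydroxymethyl)-4-(tert-butyldimethylsilyloxy)-2-oxo-5-(prop-1-en-2-yl)octahydro-1-benzofuran-6-carboxylate; trans-fused 6,12-lactone (O6 β, C11 α), 5β-OH | CC(C)(C)[Si](C)(C)O[C@@H]1[C@@H](C(C)=C)[C@](CO)(C(=O)OC)[C@@H](O)[C@H]2OC(=O)C[C@@H]21 | intermediate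
16 | the corresponding C4 aldehyde (CHO β, CO2Me α), 5β-OH free | CC(C)(C)[Si](C)(C)O[C@@H]1[C@@H](C(C)=C)[C@](C=O)(C(=O)OC)[C@@H](O)[C@H]2OC(=O)C[C@@H]21 | intermediate
17 | 5β-triethylsilyl ether of 16 | CC(C)(C)[Si](C)(C)O[C@@H]1[C@@H](C(C)=C)[C@](C=O)(C(=O)OC)[C@@H](O[Si](CC)(CC)CC)[C@H]2OC(=O)C[C@@H]21 | intermediate
18 | methyl 6-ethenyl-4-(tert-butyldimethylsilyloxy)-2-oxo-5-(prop-1-en-2-yl)-7-(triethylsilyloxy)octahydro-1-benzofuran-6-carboxylate; C4 vinyl β and CO2Me α, 9β-isopropenyl (cis-divinyl), 5β-OTES, trans-lactone, 8α-OTBS | CC(C)(C)[Si](C)(C)O[C@@H]1[C@@H](C(C)=C)[C@](C=C)(C(=O)OC)[C@@H](O[Si](CC)(CC)CC)[C@H]2OC(=O)C[C@@H]21 | intermediate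
19 | 13-norgermacra-3,9-dien-6,12-olide 15-oic acid methyl ester with 5β-OTES and 8α-OTBS; C9=C10 trans in the ring, C3=C4 with C2 cis to C5 | CC(C)(C)[Si](C)(C)O[C@@H]1/C=C(C)/CC/C=C(C(=O)OC)\[C@@H](O[Si](CC)(CC)CC)[C@H]2OC(=O)C[C@@H]21 | intermediate
20 | 5β-alcohol of 19 | CC(C)(C)[Si](C)(C)O[C@@H]1/C=C(C)/CC/C=C(C(=O)OC)\[C@@H](O)[C@H]2OC(=O)C[C@@H]21 | intermediate
21 | 5,10-epoxy (oxygen-bridged) 13-norgermacr-3-en-6,12-olide 15-oate with 8α-OTBS; bridge O β at C5 and C10, C14 methyl α | CC(C)(C)[Si](C)(C)O[C@@H]1C[C@]2(C)CCC=C(C(=O)OC)[C@@H](O2)[C@H]2OC(=O)C[C@@H]21 | intermediate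
22 | lithium enolate of lactone 21 | CC(C)(C)[Si](C)(C)O[C@@H]1C[C@]2(C)CCC=C(C(=O)OC)[C@@H](O2)[C@H]2OC(O[Li])=C[C@@H]21 | intermediate
23 | 11-(dimethylaminomethyl) lactone, C11 epimers | CC(C)(C)[Si](C)(C)O[C@@H]1C[C@]2(C)CCC=C(C(=O)OC)[C@@H](O2)[C@H]2OC(=O)C(CN(C)C)[C@@H]21 | intermediate
24 | the corresponding trimethylammonium iodide | CC(C)(C)[Si](C)(C)O[C@@H]1C[C@]2(C)CCC=C(C(=O)OC)[C@@H](O2)[C@H]2OC(=O)C(C[N+](C)(C)C)[C@@H]21.[I-] | intermediate
25 | α-methylene lactone with 8α-OTBS | CC(C)(C)[Si](C)(C)O[C@@H]1C[C@]2(C)CCC=C(C(=O)OC)[C@@H](O2)[C@H]2OC(=O)C(=C)[C@@H]21 | intermediate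
26 | 8α-alcohol (deacyl target) | O[C@@H]1C[C@]2(C)CCC=C(C(=O)OC)[C@@H](O2)[C@H]2OC(=O)C(=C)[C@@H]21 | intermediate
27 | racemic 2-hydroxy-2-methylbut-3-enoic acid | C=CC(C)(O)C(=O)O | starting material
28 | (S)-2-hydroxy-2-methylbut-3-enoic acid | C=C[C@](C)(O)C(=O)O | intermediate
29 | triethylsilyl (S)-2-methyl-2-(triethylsilyloxy)but-3-enoate | C=C[C@](C)(O[Si](CC)(CC)CC)C(=O)O[Si](CC)(CC)CC | intermediate
30 | (S)-2-methyl-2-(triethylsilyloxy)but-3-enoic acid | C=C[C@](C)(O[Si](CC)(CC)CC)C(=O)O | intermediate
31 | mixed anhydride of 30 and 2,4,6-trichlorobenzoic acid | C=C[C@](C)(O[Si](CC)(CC)CC)C(=O)OC(=O)c1c(Cl)cc(Cl)cc1Cl | intermediate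
32 | target with the side-chain hydroxyl as its triethylsilyl ether | C=C[C@](C)(O[Si](CC)(CC)CC)C(=O)O[C@@H]1C[C@]2(C)CCC=C(C(=O)OC)[C@@H](O2)[C@H]2OC(=O)C(=C)[C@@H]21 | intermediate
33 | CNP0325750.1 | C=C[C@](C)(O)C(=O)O[C@@H]1C[C@]2(C)CCC=C(C(=O)OC)[C@@H](O2)[C@H]2OC(=O)C(=C)[C@@H]21 | target

**Step count**
Total: 21 steps. Longest linear sequence: 19 steps (steps 1–17, 20, 21); steps 18–19 prepare the side-chain acid.

**Steps most likely to fail**

Step 13. The equilibrium may stay on the side of the divinylcyclohexane, or the strained ten-membered diene may revert during isolation. The fallback ties the rearrangement to the ether closure so that the diene never accumulates. It sets out from 18, whose triethylsilyl ether is removed (pyridinium p-toluenesulfonate, MeOH) to give the C5 alcohol of the cyclohexane precursor F1. F1 is heated in toluene at 130–150 °C with a catalytic amount of pyridinium p-toluenesulfonate, so that each molecule that rearranges is protonated at its strained trans C9=C10 bond and closed by O5. The acid is kept weak so that the unstrained isopropenyl group of F1 is not protonated at a competitive rate. The product is 21, where the main route is rejoined.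

Step 2. The catalyst may discriminate poorly between the two enantiotopic alkenes, and differently for the two C4 epimers of 3. The fallback replaces catalyst control by auxiliary control. It sets out from 3, which is coupled (EDC·HCl, 1-hydroxybenzotriazole, CH2Cl2) with trans-2,5-bis(methoxymethyl)pyrrolidine (one enantiomer, selected for the drawn configuration of 4) to give the C2-symmetric amide F2. Iodolactonisation of F2 with I2 in THF/H2O passes through an iminium lactone that is hydrolysed in the flask with loss of the auxiliary amine. The product is 4, where the route is rejoined.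

Step 5. Facial selectivity in the carboxylation of dienolate 9 may be low or reversed, because the C8 silyloxy group lies syn-axial to the α face of C4. The two carboxyl groups on C4 differ only in which one is reduced, so the epimer can be steered to the same alcohol. The fallback sets out from 7: the same addition and carboxylation give the C4-epimeric half-ester acid F3 (CO2H β, CO2Me α). Its acid is activated as the isobutyl carbonic anhydride F4 (isobutyl chloroformate, N-methylmorpholine, THF, −15 °C) and reduced with NaBH4 (THF/H2O, 0 °C), which leaves the α methyl ester. This gives 12 directly, one step shorter than the main line; if both epimers form they are separated and each is treated by its own reduction.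

**Further compounds**
F1 | step 13 | C5 alcohol of the cyclohexane precursor (18 without the triethylsilyl group) | CC(C)(C)[Si](C)(C)O[C@@H]1[C@@H](C(C)=C)[C@](C=C)(C(=O)OC)[C@@H](O)[C@H]2OC(=O)C[C@@H]21
F2 | step 2 | methyl 4-{2-[trans-2,5-bis(methoxymethyl)pyrrolidin-1-yl]-2-oxoethyl}cyclohexa-2,5-diene-1-carboxylate (auxiliary stereochemistry not shown) | COC(=O)C1C=CC(CC(=O)N2C(COC)CCC2COC)C=C1
F3 | step 5 | C4 epimer of 10 (CO2H β, CO2Me α) | CC(C)(C)[Si](C)(C)O[C@@H]1[C@@H](C(C)=C)[C@](C(=O)O)(C(=O)OC)C=C[C@@H]1CC(=O)N2CCCC2
F4 | step 5 | isobutyl carbonic anhydride of F3 | CC(C)(C)[Si](C)(C)O[C@@H]1[C@@H](C(C)=C)[C@](C(=O)OC(=O)OCC(C)C)(C(=O)OC)C=C[C@@H]1CC(=O)N2CCCC2
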